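The plan cuts the ring-fusion bond C5–C10 (eremophilane numbering) together with C6–C7, so that both rings of the cis-decalin open to an acyclic tetraene. Forward, one intramolecular Diels–Alder reaction closes ring A (C1–C5, C10) through the tether and ring B (C5–C10) as a cyclohexene, and sets C5, C7 and C10. It exploits that ring B carries the C8 ketone next to the C9 carbinol, the retron of a 2-silyloxy diene (C7 to C10), and that the quaternary, methyl-bearing C5 is the inner carbon of an isopropenyl-type dienophile (C5=C6). A (Z)-diene enforces the cis fusion; C4, C3 and C9 are adjusted afterwards.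

Key step: step 7

Remark: locants follow eremophilane numbering (C11–C13 isopropenyl on C7, C14 methyl on C5, C15 methyl on C4), β is the face of the C5 methyl, eremophilane-type names serve for numbering only (configuration is given by the descriptors and the SMILES), and compounds 1, 2, 5, 8, 17, 18 and 21 are taken as purchased.

Step 1
Reactants: 1 isoprene (2-methylbuta-1,3-diene); 2 catecholborane (1,3,2-benzodioxaborole)
Product: 4 4,4,5,5-tetramethyl-2-[(2Z)-2-methylbut-2-en-1-yl]-1,3,2-dioxaborolane, via catechol allylboronate 3 (not isolated)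
Conditions: Pd(PPh3)4 (1 mol%), benzene, 25 °C; then pinacol, 25 °C
Reagents that add atoms: pinacol (2,3-dimethylbutane-2,3-diol), CC(C)(O)C(C)(C)O
Why: Palladium-catalysed 1,4-hydroboration of the diene through an anti π-allyl complex should put boron on C1 and give the (Z)-allylboronate, and B–O exchange with pinacol gives the stable ester; no stereocentre is formed.

Step 2
Reactants: 5 pent-4-ynal; 4 4,4,5,5-tetramethyl-2-[(2Z)-2-methylbut-2-en-1-yl]-1,3,2-dioxaborolane
Product: 6 (3S,4S)-2,3-dimethyloct-1-en-7-yn-4-ol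
Conditions: (R)-TRIP [(R)-3,3′-bis(2,4,6-triisopropylphenyl)-1,1′-binaphthyl-2,2′-diyl hydrogen phosphate] (5 mol%), 4 Å molecular sieves, toluene, −30 °C; aqueous work-up
Reagents that add atoms: none
Why: Chiral phosphoric acid-catalysed allylboration through a closed chair (Zimmerman–Traxler) transition state, in which the (Z)-boronate gives the syn relation between the carbinol centre (later C3) and the methyl centre (later C4) and the catalyst selects the aldehyde face (the enantiomeric acid would be taken should the sense prove opposite).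

Step 3
Reactants: 6 (3S,4S)-2,3-dimethyloct-1-en-7-yn-4-ol
Product: 7 (3S,4S)-2,3-dimethyloct-1-en-7-yn-4-yl acetate
Conditions: Ac2O, pyridine, DMAP (cat.), CH2Cl2, 0 → 25 °C
Reagents that add atoms: acetic anhydride, CC(=O)OC(C)=O
Why: DMAP-catalysed acetylation of the secondary alcohol gives an ester that can later be removed without acid or fluoride; no stereocentre is touched.

Step 4
Reactants: 7 (3S,4S)-2,3-dimethyloct-1-en-7-yn-4-yl acetate; 8 3-methylbut-2-enoyl chloride
Product: 9 (3S,4S)-2,3,11-trimethyl-9-oxododeca-1,10-dien-7-yn-4-yl acetate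
Conditions: PdCl2(PPh3)2 (2 mol%), CuI (4 mol%), Et3N (1.2 equiv), THF, 25 °C
Reagents that add atoms: none
Why: Acyl Sonogashira coupling of the terminal alkyne with the acid chloride should give the cross-conjugated ynone, with the ester and the 1,1-disubstituted alkene inert.

Step 5
Reactants: 9 (3S,4S)-2,3,11-trimethyl-9-oxododeca-1,10-dien-7-yn-4-yl acetate
Product: 10 (3S,4S,9Z)-2,3,11-trimethyl-9-{[tri(propan-2-yl)silyl]oxy}dodeca-1,9,11-trien-7-yn-4-yl acetate
Conditions: TIPSOTf, Et3N, CH2Cl2, −78 → 0 °C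
Reagents that add atoms: triisopropylsilyl trifluoromethanesulfonate, CC(C)[Si](C(C)C)(C(C)C)OS(=O)(=O)C(F)(F)F
Why: Soft enolisation (silyl triflate and tertiary amine) by γ-deprotonation of the β,β-dimethyl enone, its only enolisable site, through the s-cis conformer should give the (9Z)-silyl dienol ether with the isopropenyl group cis to oxygen.

Step 6
Reactants: 10 (3S,4S,9Z)-2,3,11-trimethyl-9-{[tri(propan-2-yl)silyl]oxy}dodeca-1,9,11-trien-7-yn-4-yl acetate
Product: 11 (3S,4S,7Z,9Z)-2,3,11-trimethyl-9-{[tri(propan-2-yl)silyl]oxy}dodeca-1,7,9,11-tetraen-4-yl acetate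
Conditions: H2 (1 atm), Pd/CaCO3 poisoned with Pb(OAc)2 (Lindlar catalyst), quinoline, hexane/EtOAc, 0 °C
Reagents that add atoms: none
Why: Lindlar semi-hydrogenation adds hydrogen syn to the alkyne and should give the (7Z)-alkene, while the 1,1-disubstituted alkenes and the enol ether are not reduced.

Step 7
Reactants: 11 (3S,4S,7Z,9Z)-2,3,11-trimethyl-9-{[tri(propan-2-yl)silyl]oxy}dodeca-1,7,9,11-tetraen-4-yl acetate
Product: 12 (3S,4S,5S,7R,10R)-8-{[tri(propan-2-yl)silyl]oxy}eremophila-8,11-dien-3-yl acetate (cis-fused; 3β-OAc, 4α-CH3, 5β-CH3, 7β-isopropenyl, 10β-H)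
Conditions: CH2Cl2 (0.02 M), BHT, Et3N (trace), 13 kbar, 80 °C
Reagents that add atoms: none
Why: A concerted, suprafacial [4+2] cycloaddition of the 2-silyloxy diene C7=C8–C9=C10 with the unactivated 1,1-disubstituted alkene C5=C6 forms C5–C10 and C6–C7 in one event; the closest known reaction type is the Type 1 intramolecular Diels–Alder reaction of 1,7,9-decatrienes, here run under high pressure. Ring A (C10–C1–C2–C3–C4–C5) closes through the four-carbon tether in a chair-like six-membered array, and ring B (C5–C10) closes as the cyclohexene whose enol ether marks C8. Because the tether sits on the inside (Z) position of C10, only the transition state with the C5 methyl under the diene can be reached, so H-10 and the C5 methyl end cis (cis-decalin) and the outside isopropenyl group at C7 ends cis to H-10. The face of the dienophile is chosen by the C3/C4 pair: acetoxy and methyl both sit equatorial on the chair tether with the allylic C4–H eclipsing the C5 methyl, which places the C4 methyl trans and the C3 acetoxy cis to the C5 methyl. The step needs the cycloaddition to outrun the 1,5-hydrogen shift open to (Z)-dienes, which pressure should secure because only the cycloaddition has a large negative activation volume; the trans relation of isopropenyl and C9 across C7=C8 excludes a 6π-electrocyclisation.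

Step 8
Reactants: 12 (3S,4S,5S,7R,10R)-8-{[tri(propan-2-yl)silyl]oxy}eremophila-8,11-dien-3-yl acetate
Product: 13 (3S,4S,5S,7R,10R)-8-{[tri(propan-2-yl)silyl]oxy}eremophila-8,11-dien-3-ol (3β-OH, 4α-CH3)
Conditions: K2CO3 (0.2 equiv), MeOH, 0 → 25 °C
Reagents that add atoms: none
Why: Base-catalysed transesterification (methanolysis) removes the acetate, and the bulky triisopropylsilyl enol ether should survive these conditions.

Step 9
Reactants: 13 (3S,4S,5S,7R,10R)-8-{[tri(propan-2-yl)silyl]oxy}eremophila-8,11-dien-3-ol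
Product: 14 (4S,5S,7R,10R)-8-{[tri(propan-2-yl)silyl]oxy}eremophila-8,11-dien-3-one (4α-CH3)
Conditions: (n-Pr4N)RuO4 (5 mol%), N-methylmorpholine N-oxide, 4 Å molecular sieves, CH2Cl2, 25 °C
Reagents that add atoms: none
Why: Ley–Griffith oxidation of the secondary alcohol under neutral conditions should leave the silyl enol ether and the isopropenyl group untouched.

Step 10
Reactants: 14 (4S,5S,7R,10R)-8-{[tri(propan-2-yl)silyl]oxy}eremophila-8,11-dien-3-one
Product: 15 (4R,5S,7R,10R)-8-{[tri(propan-2-yl)silyl]oxy}eremophila-8,11-dien-3-one (4β-CH3)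
Conditions: NaOMe (0.3 equiv), MeOH/THF, 25 °C
Reagents that add atoms: none
Why: Base-mediated epimerisation through the C3 enolate under thermodynamic control should favour the 4β-methyl epimer, because only then can the decalin hold the C4 methyl and the C7 isopropenyl group both equatorial, whereas the 4α epimer must place one of them syn-axial.

Step 11
Reactants: 15 (4R,5S,7R,10R)-8-{[tri(propan-2-yl)silyl]oxy}eremophila-8,11-dien-3-one
Product: 16 (3S,4R,5S,7R,10R)-8-{[tri(propan-2-yl)silyl]oxy}eremophila-8,11-dien-3-ol (3β-OH axial, 4β-CH3)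
Conditions: LiBH(s-Bu)3 (L-Selectride), THF, −78 °C; then H2O
Reagents that add atoms: none
Why: Ketone reduction with a bulky trialkylborohydride, in which the axial C5 methyl blocks the axial trajectory at C3 (1,3-diaxial), so hydride should enter equatorially and give the axial 3β-alcohol.

Step 12
Reactants: 17 (2R)-pent-4-en-2-ol; 18 angelic acid [(2Z)-2-methylbut-2-enoic acid]
Product: 20 (2R)-pent-4-en-2-yl (2Z)-2-methylbut-2-enoate, via mixed anhydride 19 (not isolated)
Conditions: 2,4,6-trichlorobenzoyl chloride, Et3N, toluene, 25 °C; then 17, 80 °C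
Reagents that add atoms: none
Why: Yamaguchi-type esterification through the mixed anhydride without a nucleophilic catalyst should keep the (Z) geometry of the angelate, and O-acylation leaves the carbinol centre untouched.

Step 13
Reactants: 20 (2R)-pent-4-en-2-yl (2Z)-2-methylbut-2-enoate; 21 acrylic acid
Product: 22 (2E,5R)-5-{[(2Z)-2-methylbut-2-enoyl]oxy}hex-2-enoic acid
Conditions: RuCl2(H2IMes)(=CH–C6H4-2-O-i-Pr) (second-generation Hoveyda–Grubbs catalyst, 5 mol%), CH2Cl2, 40 °C
Reagents that add atoms: none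
Why: Olefin cross-metathesis of the terminal alkene with acrylic acid should give the (E)-enoic acid as the thermodynamic product, and the trisubstituted angelate alkene does not take part.

Step 14
Reactants: 16 (3S,4R,5S,7R,10R)-8-{[tri(propan-2-yl)silyl]oxy}eremophila-8,11-dien-3-ol; 22 (2E,5R)-5-{[(2Z)-2-methylbut-2-enoyl]oxy}hex-2-enoic acid
Product: 23 (3R,4R,5S,7R,10R)-8-{[tri(propan-2-yl)silyl]oxy}eremophila-8,11-dien-3-yl (2E,5R)-5-{[(2Z)-2-methylbut-2-enoyl]oxy}hex-2-enoate (3α-ester)
Conditions: PPh3, diisopropyl azodicarboxylate, toluene, 0 → 25 °C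
Reagents that add atoms: none
Why: Mitsunobu esterification, in which the carboxylate displaces the alkoxyphosphonium of the axial 3β-alcohol in an SN2 step with inversion and so should set the equatorial 3α-ester of the target.

Step 15
Reactants: 23 (3R,4R,5S,7R,10R)-8-{[tri(propan-2-yl)silyl]oxy}eremophila-8,11-dien-3-yl (2E,5R)-5-{[(2Z)-2-methylbut-2-enoyl]oxy}hex-2-enoate
Product: 25 (3R,4R,5R,7R,9R,10S)-9-hydroxy-8-oxoeremophil-11-en-3-yl (2E,5R)-5-{[(2Z)-2-methylbut-2-enoyl]oxy}hex-2-enoate (CNP0210874.1), via silyloxy epoxide 24 (not isolated)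
Conditions: dimethyldioxirane (1.1 equiv), acetone/CH2Cl2, −40 °C; then HF·pyridine, THF, 0 °C
Reagents that add atoms: dimethyldioxirane, CC1(C)OO1
Why: Rubottom oxidation, in which the electron-rich silyl enol ether is epoxidised chemoselectively on the open β face of ring B (the α face is covered by ring A) and fluoride-induced desilylation opens the silyloxy epoxide to the α-hydroxy ketone with the 9β-hydroxyl; no base is present, so C7 and the deconjugated isopropenyl group should be kept.

Compound list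
1 | isoprene (2-methylbuta-1,3-diene) | C=CC(C)=C | starting material
2 | catecholborane (1,3,2-benzodioxaborole) | B1Oc2ccccc2O1 | starting material
3 | 2-[(2Z)-2-methylbut-2-en-1-yl]-1,3,2-benzodioxaborole | C/C=C(C)\CB1Oc2ccccc2O1 | intermediate
4 | 4,4,5,5-tetramethyl-2-[(2Z)-2-methylbut-2-en-1-yl]-1,3,2-dioxaborolane | C/C=C(C)\CB1OC(C)(C)C(C)(C)O1 | intermediate
5 | pent-4-ynal | C#CCCC=O | starting material
6 | (3S,4S)-2,3-dimethyloct-1-en-7-yn-4-ol | C#CCC[C@H](O)[C@@H](C)C(C)=C | intermediate
7 | (3S,4S)-2,3-dimethyloct-1-en-7-yn-4-yl acetate | C#CCC[C@H](OC(C)=O)[C@@H](C)C(C)=C | intermediate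
8 | 3-methylbut-2-enoyl chloride | CC(C)=CC(Cl)=O | starting material
9 | (3S,4S)-2,3,11-trimethyl-9-oxododeca-1,10-dien-7-yn-4-yl acetate | CC(C)=CC(=O)C#CCC[C@H](OC(C)=O)[C@@H](C)C(C)=C | intermediate
10 | (3S,4S,9Z)-2,3,11-trimethyl-9-{[tri(propan-2-yl)silyl]oxy}dodeca-1,9,11-trien-7-yn-4-yl acetate | C=C(C)/C=C(\O[Si](C(C)C)(C(C)C)C(C)C)C#CCC[C@H](OC(C)=O)[C@@H](C)C(C)=C | intermediate
11 | (3S,4S,7Z,9Z)-2,3,11-trimethyl-9-{[tri(propan-2-yl)silyl]oxy}dodeca-1,7,9,11-tetraen-4-yl acetate | C=C(C)/C=C(O[Si](C(C)C)(C(C)C)C(C)C)/C=C\CC[C@H](OC(C)=O)[C@@H](C)C(C)=C | intermediate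
12 | (3S,4S,5S,7R,10R)-8-{[tri(propan-2-yl)silyl]oxy}eremophila-8,11-dien-3-yl acetate (3β-OAc, 4α-CH3, 5β-CH3, 7β-isopropenyl, 10β-H) | C=C(C)[C@H]1C[C@@]2(C)[C@H](CC[C@H](OC(C)=O)[C@H]2C)C=C1O[Si](C(C)C)(C(C)C)C(C)C | intermediate
13 | (3S,4S,5S,7R,10R)-8-{[tri(propan-2-yl)silyl]oxy}eremophila-8,11-dien-3-ol (3β-OH, 4α-CH3) | C=C(C)[C@H]1C[C@@]2(C)[C@H](CC[C@H](O)[C@H]2C)C=C1O[Si](C(C)C)(C(C)C)C(C)C | intermediate
14 | (4S,5S,7R,10R)-8-{[tri(propan-2-yl)silyl]oxy}eremophila-8,11-dien-3-one (4α-CH3) | C=C(C)[C@H]1C[C@@]2(C)[C@H](CCC(=O)[C@H]2C)C=C1O[Si](C(C)C)(C(C)C)C(C)C | intermediate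
15 | (4R,5S,7R,10R)-8-{[tri(propan-2-yl)silyl]oxy}eremophila-8,11-dien-3-one (4β-CH3) | C=C(C)[C@H]1C[C@@]2(C)[C@H](CCC(=O)[C@@H]2C)C=C1O[Si](C(C)C)(C(C)C)C(C)C | intermediate
16 | (3S,4R,5S,7R,10R)-8-{[tri(propan-2-yl)silyl]oxy}eremophila-8,11-dien-3-ol (3β-OH, 4β-CH3) | C=C(C)[C@H]1C[C@@]2(C)[C@H](CC[C@H](O)[C@@H]2C)C=C1O[Si](C(C)C)(C(C)C)C(C)C | intermediate
17 | (2R)-pent-4-en-2-ol | C=CC[C@@H](C)O | starting material
18 | angelic acid [(2Z)-2-methylbut-2-enoic acid] | C/C=C(/C)C(=O)O | starting material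
19 | (2Z)-2-methylbut-2-enoic 2,4,6-trichlorobenzoic anhydride | C/C=C(/C)C(=O)OC(=O)c1c(Cl)cc(Cl)cc1Cl | intermediate
20 | (2R)-pent-4-en-2-yl (2Z)-2-methylbut-2-enoate | C=CC[C@@H](C)OC(=O)/C(C)=C\C | intermediate
21 | acrylic acid (prop-2-enoic acid) | C=CC(=O)O | starting material
22 | (2E,5R)-5-{[(2Z)-2-methylbut-2-enoyl]oxy}hex-2-enoic acid | OC(=O)/C=C/C[C@@H](C)OC(=O)/C(C)=C\C | intermediate
23 | (3R,4R,5S,7R,10R)-8-{[tri(propan-2-yl)silyl]oxy}eremophila-8,11-dien-3-yl (2E,5R)-5-{[(2Z)-2-methylbut-2-enoyl]oxy}hex-2-enoate | C=C(C)[C@H]1C[C@@]2(C)[C@H](CC[C@@H](OC(=O)/C=C/C[C@@H](C)OC(=O)/C(C)=C\C)[C@@H]2C)C=C1O[Si](C(C)C)(C(C)C)C(C)C | intermediate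
24 | (3R,4R,5R,7R,8R,9R,10S)-8,9-epoxy-8-{[tri(propan-2-yl)silyl]oxy}eremophil-11-en-3-yl (2E,5R)-5-{[(2Z)-2-methylbut-2-enoyl]oxy}hex-2-enoate (8β,9β-epoxide) | C=C(C)[C@H]1C[C@@]2(C)[C@H](CC[C@@H](OC(=O)/C=C/C[C@@H](C)OC(=O)/C(C)=C\C)[C@@H]2C)[C@H]3O[C@@]13O[Si](C(C)C)(C(C)C)C(C)C | intermediate
25 | (3R,4R,5R,7R,9R,10S)-9-hydroxy-8-oxoeremophil-11-en-3-yl (2E,5R)-5-{[(2Z)-2-methylbut-2-enoyl]oxy}hex-2-enoate (CNP0210874.1) | C=C(C)[C@H]1C[C@@]2(C)[C@H](CC[C@@H](OC(=O)/C=C/C[C@@H](C)OC(=O)/C(C)=C\C)[C@@H]2C)[C@@H](O)C1=O | target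

Total step count: 15. Longest linear sequence: 13 steps (steps 1–11, 14 and 15; steps 12 and 13 build the side-chain acid 22).

Steps most likely to fail

1. Step 7. The cycloaddition of the unactivated alkene may be too slow, so that the 1,5-hydrogen shift of the (Z)-diene or loss of the enol ether takes over. The fallback replaces the pericyclic step by a metal-templated, stepwise [4+2]: compound 11 is treated with a cationic rhodium catalyst made from [RhCl(C8H14)2]2, AgSbF6 and P(OCH(CF3)2)3 in 1,2-dichloroethane at 25–55 °C (oxidative cyclisation of diene and alkene at the metal, then reductive elimination). This sets out from compound 11, should return directly at compound 12, and makes no new compound (F0).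

2. Step 14. Displacement at the hindered axial alcohol may give elimination or incomplete inversion, and the phosphine may isomerise the angelate. The fallback sets out from ketone 15: an equilibrating Meerwein–Ponndorf–Verley reduction (Al(O-i-Pr)3, propan-2-ol, toluene, 80 °C) should give the more stable equatorial alcohol (3R,4R,5S,7R,10R)-8-{[tri(propan-2-yl)silyl]oxy}eremophila-8,11-dien-3-ol F1. This is acylated with acid 22 under Yamaguchi conditions (2,4,6-trichlorobenzoyl chloride, Et3N, then DMAP, toluene, 25 °C) with retention, returning at compound 23.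

3. Step 5. The amine may add to the silyl-activated ynone, or the enol ether may form with the wrong geometry. The fallback sets out from ynone 9: it is first semi-hydrogenated (H2, Pd/CaCO3 poisoned with Pb(OAc)2, quinoline, 0 °C) to the dienone (3S,4S,7Z)-2,3,11-trimethyl-9-oxododeca-1,7,10-trien-4-yl acetate F2. The less electrophilic dienone is then silylated by soft enolisation (TIPSOTf, i-Pr2NEt, CH2Cl2, −78 °C), returning at compound 11.

Further compounds
F0 | step 7 | none | none
F1 | step 14 | (3R,4R,5S,7R,10R)-8-{[tri(propan-2-yl)silyl]oxy}eremophila-8,11-dien-3-ol (3α-OH, 4β-CH3) | C=C(C)[C@H]1C[C@@]2(C)[C@H](CC[C@@H](O)[C@@H]2C)C=C1O[Si](C(C)C)(C(C)C)C(C)C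
F2 | step 5 | (3S,4S,7Z)-2,3,11-trimethyl-9-oxododeca-1,7,10-trien-4-yl acetate | CC(C)=CC(=O)/C=C\CC[C@H](OC(C)=O)[C@@H](C)C(C)=C
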